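**Assumption:** the target has no stereocentre (it is achiral), so no stereocontrol is needed; the SMILES is read as 3-henicosyl-2,5-dihydroxy-6-methyl-1,4-benzoquinone with a linear C21 chain.

## Retrosynthetic overview

1. No ring is built: the carbocycle is the benzene ring of hydroquinone 1, dearomatised and doubly hydroxylated (through quinones 2 and 3) to the symmetric 2,5-dihydroxy-1,4-benzoquinone 4.
2. Key disconnection, ring–C21 bond: 4 + docosanoic (behenic) acid 5 ⇒ mono-alkyl quinone 6 by decarboxylative radical C–H alkylation. The C22 acid loses CO2, so the odd C21 chain comes from a cheap even-chain fatty acid, and mono-alkylation breaks the symmetry of 4.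
3. Last disconnection, ring–CH3 bond: 6 + formaldehyde ⇒ target 8 by reductive C-methylation through quinone methide 7.
4. Order: oxygen pattern (step 1), long chain (step 2), methyl (step 3); no protecting groups.

## Route

Step 1
Reactants: 1 hydroquinone (benzene-1,4-diol)
Product: 4 2,5-dihydroxy-1,4-benzoquinone, via 1,4-benzoquinone 2 (not isolated), via 2-hydroxy-1,4-benzoquinone 3 (not isolated)
Conditions: 30% H2O2 (3.3 equiv, slow addition), 50% aq. NaOH, 45–50 °C; then conc. HCl, 0 °C
Reagents that add atoms: hydrogen peroxide, OO; sodium hydroxide (aqueous hydroxide), [Na+].[OH-]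
Why: Alkaline-peroxide oxidative dearomatisation (a known preparation of 4): 1 is oxidised to 2, hydroxide adds in a Michael sense and the adduct is re-oxidised to 3, whose hydroxy-enone half is deactivated as a vinylogous carboxylate so the second oxygen enters para to the first, and the insoluble disodium salt of 4 is shielded from over-oxidation; no stereocentre is formed.

Step 2
Reactants: 4 2,5-dihydroxy-1,4-benzoquinone (3 equiv); 5 docosanoic acid (behenic acid, 1 equiv)
Product: 6 3-henicosyl-2,5-dihydroxy-1,4-benzoquinone
Conditions: AgNO3 (0.2 equiv), (NH4)2S2O8 (1.5 equiv, added over 2 h), MeCN/H2O 2:1 (0.1 M H2SO4), 80 °C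
Reagents that add atoms: none
Why: Jacobsen–Torssell (Minisci-type) silver/persulfate decarboxylative radical alkylation: Ag(II) oxidises the carboxylate of 5, loss of CO2 leaves the nucleophilic primary henicosyl radical, which adds to one of the two equivalent ring C–H carbons of 4 (β to a C=O, captodatively stabilised adduct), and oxidation with loss of H+ restores the quinone, so the excess of symmetric 4 is desymmetrised by mono-alkylation with no regiochemical question; no stereocentre is formed.

Step 3
Reactants: 6 3-henicosyl-2,5-dihydroxy-1,4-benzoquinone
Product: 8 3-henicosyl-2,5-dihydroxy-6-methyl-1,4-benzoquinone, via quinone methide 7 (not isolated)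
Conditions: 37% aq. HCHO (1.5 equiv, slow addition), Hantzsch ester (diethyl 2,6-dimethyl-1,4-dihydropyridine-3,5-dicarboxylate, 2.5 equiv), L-proline (20 mol%), CH2Cl2/EtOH 4:1, 25–35 °C; air work-up
Reagents that add atoms: formaldehyde, C=O
Why: Organocatalytic three-component reductive alkylation (Knoevenagel condensation then Hantzsch-ester transfer hydrogenation): the proline iminium of formaldehyde is attacked by the only remaining nucleophilic ring carbon of the vinylogous acid 6, elimination gives 7, and conjugate hydride transfer to its exocyclic CH2 creates the methyl group and regenerates the dihydroxyquinone; no stereocentre is formed.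

## Compound list

1 | hydroquinone (benzene-1,4-diol) | Oc1ccc(O)cc1 | starting material
2 | 1,4-benzoquinone | O=C1C=CC(=O)C=C1 | intermediate (not isolated)
3 | 2-hydroxy-1,4-benzoquinone | O=C1C=CC(=O)C(O)=C1 | intermediate (not isolated)
4 | 2,5-dihydroxy-1,4-benzoquinone | O=C1C=C(O)C(=O)C=C1O | intermediate
5 | docosanoic acid (behenic acid) | CCCCCCCCCCCCCCCCCCCCCC(=O)O | starting material
6 | 3-henicosyl-2,5-dihydroxy-1,4-benzoquinone | CCCCCCCCCCCCCCCCCCCCCC1=C(O)C(=O)C=C(O)C1=O | intermediate
7 | 3-henicosyl-4-hydroxy-6-methylidenecyclohex-3-ene-1,2,5-trione (quinone methide) | C=C1C(=O)C(O)=C(CCCCCCCCCCCCCCCCCCCCC)C(=O)C1=O | intermediate (not isolated)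
8 | 3-henicosyl-2,5-dihydroxy-6-methyl-1,4-benzoquinone (2-henicosyl-3,6-dihydroxy-5-methylcyclohexa-2,5-diene-1,4-dione) | CCCCCCCCCCCCCCCCCCCCCC1=C(O)C(=O)C(C)=C(O)C1=O | target

## Step count and risks

Total step count: 3. Longest linear sequence: 3 steps (1 → 4 → 6 → 8).

Steps most likely to fail, most risky first:

**Step 2 (radical mono-alkylation).** The risks are the poor solubility of 5 in the aqueous medium, silver salts of 4 precipitating, oxidative loss of the electron-rich quinone, and a second alkylation of 6. The fallback replaces the radical bond formation by a polar reductive alkylation. It sets out from 4 and comes back at 6. Purchased henicosan-1-ol F1 is oxidised (TEMPO cat., PhI(OAc)2, CH2Cl2, rt) to henicosanal F2. F2 is then condensed with 4 (L-proline cat., Hantzsch ester, CH2Cl2, rt) through the transient alkylidene 6-henicosylidene-4-hydroxycyclohex-3-ene-1,2,5-trione F3, which is reduced in the flask by the Hantzsch ester to 6.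

**Step 3 (reductive methylation).** The risks are Michael addition of a second molecule of 6 to the very electrophilic methide 7 (methylene-bridged dimer) and partial reduction of the quinone by the Hantzsch ester. The fallback changes from the polar condensation/hydride sequence to a radical C–H methylation. It sets out from 6 and comes back at 8. 6 is heated in acetic acid as the methyl-radical source, either under the Ag(I)/persulfate conditions of step 2 or with Pb(OAc)4 at 80–90 °C (Fieser-type quinone methylation); the methyl radical adds to the single free ring position and re-oxidation gives 8 directly. No new compound is formed on this way (F0).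

**Step 1 (dearomatising double hydroxylation).** The risks are over-oxidation and ring cleavage if temperature or peroxide dosing drift. The fallback introduces the two oxygens as amines and then hydrolyses. It sets out from 1 and comes back at 4. 1 is stirred with morpholine (4 equiv) and Cu(OAc)2 (5 mol%) under O2 in MeOH at rt; quinone 2 forms in situ and takes up two amines para to each other with re-oxidation to give 2,5-dimorpholino-1,4-benzoquinone F4. Heating F4 in 2 M aq. H2SO4 hydrolyses both vinylogous amides and gives 4.

## Further compounds

F1 | step 2 | henicosan-1-ol (purchased) | CCCCCCCCCCCCCCCCCCCCCO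
F2 | step 2 | henicosanal | CCCCCCCCCCCCCCCCCCCCC=O
F3 | step 2 | 6-henicosylidene-4-hydroxycyclohex-3-ene-1,2,5-trione (transient, C=C geometry not defined) | CCCCCCCCCCCCCCCCCCCCC=C1C(=O)C(O)=CC(=O)C1=O
F0 | step 3 | none | none
F4 | step 1 | 2,5-dimorpholino-1,4-benzoquinone | O=C1C=C(N2CCOCC2)C(=O)C=C1N3CCOCC3
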